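**Assumptions**
- The target has no stereocentres (achiral aryl ester), so the "single enantiomer" requirement is trivially met and nothing needs to be controlled.
- The acyl chain is read as C32 (dotriacontanoyl, carbonyl carbon included), so the target is tyrosol dotriacontanoate. If the chain were a different length, only the alkyl bromide in Step 2 would change.

**Retrosynthetic overview**
1. I avoid the acid + tyrosol esterification. The ester is disconnected by Pd-catalysed linear-selective hydroalkoxycarbonylation, which forms the C–C bond and the acyl–O bond together from a terminal C31 alkene, CO and tyrosol.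
2. The C31 terminal alkene comes from a Cu-catalysed sp3–sp3 Kumada coupling of non-8-enylMgBr with 1-bromodocosane.
3. No rings are formed (the only ring is the aromatic ring of tyrosol) and there are no stereocentres.

---

**Step 1**
Reactants: 1 (9-bromo-1-nonene), 2 (magnesium turnings)
Product: 3 (non-8-en-1-ylmagnesium bromide)
Conditions: Mg, I2 (cat.), THF, 25 → 50 °C, 2 h
Reagents that add atoms: Mg, [Mg]
Why: Standard Grignard formation at a primary alkyl bromide; the isolated terminal alkene is inert to Mg and is too far from the carbanion to cyclise. No stereocentre is formed.

**Step 2**
Reactants: 3 (non-8-en-1-ylmagnesium bromide, 1.5 equiv), 4 (1-bromodocosane)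
Product: 5 (hentriacont-1-ene)
Conditions: Li2CuCl4 (3 mol%), THF, 0 → 35 °C, 12 h; quench with aq. NH4Cl; recrystallise from hot acetone/hexane
Reagents that add atoms: none (Li2CuCl4 is catalytic)
Why: Kochi–Schlosser Cu-catalysed coupling of a primary alkyl Grignard with a primary alkyl bromide joins the C9 and C22 fragments into the C31 chain and leaves the terminal alkene untouched. The excess Grignard's homodimer (1,17-octadecadiene) is much shorter and stays in the mother liquor during recrystallisation. No stereocentre is formed.

**Step 3**
Reactants: 5 (hentriacont-1-ene), 6 (tyrosol, 3 equiv), 7 (carbon monoxide)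
Product: 8 (tyrosol dotriacontanoate, the target)
Conditions: Pd(OAc)2 (1 mol%), DTBPX [1,2-bis(di-tert-butylphosphinomethyl)benzene] (4 mol%), MsOH (5 mol%), CO (40 bar), toluene/1,4-dioxane 1:1, 100 °C, 24 h; wash with aqueous NaHCO3 and water to remove tyrosol; recrystallise
Reagents that add atoms: carbon monoxide, [C-]#[O+]
Why: Pd–H hydroalkoxycarbonylation with a bulky, wide-bite-angle diphosphine gives the linear (anti-Markovnikov) alkyl–Pd, then acyl–Pd, which is alcoholysed. Any Pd–H chain-walked internal isomers are also funnelled to the linear acyl–Pd, so the C32 linear ester forms. The unhindered, more nucleophilic primary alcohol of tyrosol reacts in preference to the weakly nucleophilic phenol, so no protecting group is needed. No stereocentre is formed.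

---

**Self-check**
- **Target match:** 8 is an ArCH2CH2–O–C(=O)–(CH2)30CH3 ester with a para-OH phenol, which matches the target SMILES (no rings other than the benzene ring, no stereocentres).
- **Atom count:**
  - Step 1: C9H17Br + Mg → C9H17MgBr.
  - Step 2: C9H17MgBr + C22H45Br → C31H62 + MgBr2.
  - Step 3: C31H62 + CO + C8H10O2 → C40H72O3, which is tyrosol plus a C32 acyl group.
- **Functional-group survival:**
  - The alkene survives the Grignard and Cu conditions.
  - The free phenol and primary alcohol are present only in Step 3, where they are compatible with Pd/CO.
  - The only acid-related risk is phenol alkylation by the alkene at 5 mol% MsOH, which is kept low by the low acid loading.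
- **Stereochemistry:** the target has no stereocentres, so none needs to be set or can be scrambled.

---

**Compound list**

| No. | Name | SMILES | Role |
|---|---|---|---|
| 1 | 9-Bromo-1-nonene | C=CCCCCCCCBr | starting material |
| 2 | Magnesium | [Mg] | starting material |
| 3 | Non-8-en-1-ylmagnesium bromide | C=CCCCCCCC[Mg]Br | intermediate |
| 4 | 1-Bromodocosane | CCCCCCCCCCCCCCCCCCCCCCBr | starting material |
| 5 | Hentriacont-1-ene | C=CCCCCCCCCCCCCCCCCCCCCCCCCCCCCC | intermediate |
| 6 | Tyrosol (4-(2-hydroxyethyl)phenol) | OCCc1ccc(O)cc1 | starting material |
| 7 | Carbon monoxide | [C-]#[O+] | starting material (reagent) |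
| 8 | Basalethanolide A (tyrosol dotriacontanoate) | CCCCCCCCCCCCCCCCCCCCCCCCCCCCCCCC(=O)OCCc1ccc(O)cc1 | target |

**Total steps:** 3. **Longest linear sequence:** 3 (1 → 3 → 5 → 8).

**Three steps most likely to fail**
1. **Step 3 (chemoselectivity, linearity, and waxy C31 alkene solubility):** Phenol alkylation, phenyl ester formation or branched ester could form, and the alkene is poorly soluble.
   - Fallback: run the same Pd/DTBPX carbonylation with methanol to give methyl dotriacontanoate, then transesterify with tyrosol using immobilised lipase (Novozym 435, 70 °C, vacuum, primary-OH selective).
2. **Step 2 (Kumada coupling of a poorly soluble C22 bromide):** Reduction or elimination of docosyl bromide and Grignard homocoupling are the risks.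
   - Fallback: skip the alkyl–alkyl coupling and build the C31 skeleton by Grubbs-II cross-metathesis of methyl 10-undecenoate with 1-tricosene, then hydrogenate (H2, Pd/C, warm THF), then lipase transesterification with tyrosol.
3. **Step 1 (Grignard formation, low risk):** Wurtz coupling could lower the titre.
   - Fallback: prepare the 9-carbon nucleophile as the organozinc (Zn dust/LiCl) and couple with docosyl bromide under Ni or Cu catalysis (Negishi-type) instead of the Grignard/Li2CuCl4 pair.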